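## Retrosynthetic overview
- Kazinol B comes from global O-demethylation of a 7-methoxyflavan that carries a methyl ether on the B-ring phenol.
- The 2-arylchroman is disconnected at O1–C2 and C3–C4 into an o-quinone methide (from 2-hydroxy-4-methoxybenzyl alcohol) and an electron-rich styrene. A chiral-Brønsted-acid-catalysed oxa-[4+2] closes the chroman ring and sets the only stereocentre.
- The styrene comes from Wittig methylenation of an ortho-prenylated chromene aldehyde. The prenyl group is installed by directed ortho-lithiation/prenylation, and the chromene aldehyde comes from vanillin and prenal.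
- Ring order: the 2,2-dimethylchromene is formed first, and the chroman ring is formed last, in the key step.

Assumptions:
- The α-amino-alkoxide/OMe cooperative lithiation occurs at C7, between the two directing groups.
- Both TRIP enantiomers are commercially available. The one that gives the (S)-flavan is chosen after a first screen; (S)-TRIP is written below.

## Route

**Step 1**
Reactants: 1 vanillin; 2 3-methylbut-2-enal (prenal)
Product: 3 8-methoxy-2,2-dimethyl-2H-chromene-6-carbaldehyde
Conditions: pyridine, 115 °C, 24 h (or EDDA cat., xylene, reflux)
Reagents that add atoms: none (2 is the listed reactant; H2O is lost)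
Why: Phenol–enal condensation followed by oxa-6π-electrocyclisation is the standard 2,2-dimethylchromene synthesis, and it is regioselective because vanillin has only one free position ortho to the 4-OH.

**Step 2**
Reactants: 3; 4 prenyl bromide
Product: 5 8-methoxy-2,2-dimethyl-7-(3-methylbut-2-en-1-yl)-2H-chromene-6-carbaldehyde
Conditions: (i) LiN(Me)CH2CH2NMe2 (from N,N,N′-trimethylethylenediamine/n-BuLi), THF, 0 °C; (ii) n-BuLi, –20 °C, 3 h; (iii) CuI (10 mol%), 4, –78 → 0 °C; sat. aq. NH4Cl workup
Reagents that add atoms: prenyl bromide (4), CC(C)=CCBr
Why: Comins-type directed ortho-metalation through the in situ α-amino alkoxide, reinforced by the adjacent OMe, puts lithium at C7. Cu-catalysed SN2 alkylation with prenyl bromide gives the linear prenyl group, and workup collapses the aminal back to the aldehyde.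

**Step 3**
Reactants: 5; 6 methyltriphenylphosphonium bromide
Product: 7 6-ethenyl-8-methoxy-2,2-dimethyl-7-(3-methylbut-2-en-1-yl)-2H-chromene
Conditions: 6, KOtBu, THF, 0 °C → rt, 3 h
Reagents that add atoms: methyltriphenylphosphonium bromide (6), C[P+](c1ccccc1)(c1ccccc1)c1ccccc1.[Br-] (supplies the =CH2)
Why: Wittig methylenation converts the aldehyde into the styrene, and the chromene alkene, prenyl group and OMe are inert to the ylide.

**Step 4**
Reactants: 8 2-hydroxy-4-methoxybenzaldehyde
Product: 9 2-hydroxy-4-methoxybenzyl alcohol
Conditions: NaBH4, MeOH, 0 °C, 1 h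
Reagents that add atoms: none (hydride adds H only)
Why: Chemoselective aldehyde reduction gives the bench-stable o-QM precursor, which is used fresh.

**Step 5**
Reactants: 7 styrene; 9 2-hydroxy-4-methoxybenzyl alcohol (2 equiv, added in two portions); catalyst 10 (S)-TRIP
Product: 11 (S)-7-methoxy-2-[8-methoxy-2,2-dimethyl-7-(3-methylbut-2-en-1-yl)-2H-chromen-6-yl]chromane
Conditions: 10 (10 mol%), toluene (0.05 M), 4 Å MS, 50–60 °C, 48 h
Reagents that add atoms: none (9 is the listed reactant; H2O is lost)
Why: Proposed new method: the chiral phosphoric acid dehydrates 9 to the 4-methoxy-substituted o-quinone methide and holds it as a hydrogen-bonded ion pair. The nucleophilic CH2 terminus of the p-alkoxystyrene attacks the o-QM methylene carbon, and the resulting p-alkoxybenzylic cation (or a concerted asynchronous transition state) is closed by the phenol O–H···phosphate. The anion's chiral pocket fixes the facial approach, so C2 forms as (S). The closest known reaction type is the CPA-catalysed inverse-electron-demand oxa-Diels–Alder of in situ o-QMs with enol ethers, enamides and 3-vinylindoles, here extended to a simple electron-rich styrene. The p-alkoxystyrene is the most cation-stabilising alkene present, so it should outcompete the prenyl and chromene alkenes.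

**Step 6**
Reactants: 11
Product: 12 (S)-Kazinol B
Conditions: NaSEt (8 equiv), DMF, 130 °C, 4 h, Ar; then aq. NH4Cl
Reagents that add atoms: none (the methyl groups leave as EtSMe)
Why: SN2 thiolate O-demethylation cleaves both aryl methyl ethers (the crowded, twisted B-ring OMe goes fastest), and the alkenes, the benzylic chroman ether and the C2 stereocentre are untouched because basic conditions cannot ionise or epimerise it.

## Compound list
1 | vanillin (4-hydroxy-3-methoxybenzaldehyde) | COc1cc(C=O)ccc1O | starting material
2 | 3-methylbut-2-enal (prenal) | CC(C)=CC=O | starting material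
3 | 8-methoxy-2,2-dimethyl-2H-chromene-6-carbaldehyde | COc1cc(C=O)cc2c1OC(C)(C)C=C2 | intermediate
4 | prenyl bromide (1-bromo-3-methylbut-2-ene) | CC(C)=CCBr | starting material
5 | 8-methoxy-2,2-dimethyl-7-(3-methylbut-2-en-1-yl)-2H-chromene-6-carbaldehyde | COc1c(CC=C(C)C)c(C=O)cc2c1OC(C)(C)C=C2 | intermediate
6 | methyltriphenylphosphonium bromide | C[P+](c1ccccc1)(c1ccccc1)c1ccccc1.[Br-] | starting material
7 | 6-ethenyl-8-methoxy-2,2-dimethyl-7-(3-methylbut-2-en-1-yl)-2H-chromene | C=Cc1cc2C=CC(C)(C)Oc2c(OC)c1CC=C(C)C | intermediate
8 | 2-hydroxy-4-methoxybenzaldehyde | COc1ccc(C=O)c(O)c1 | starting material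
9 | 2-hydroxy-4-methoxybenzyl alcohol | COc1ccc(CO)c(O)c1 | intermediate
10 | (S)-TRIP, commercially available catalyst: (S)-3,3′-bis(2,4,6-triisopropylphenyl)-1,1′-binaphthyl-2,2′-diyl hydrogen phosphate (the SMILES omits the axial descriptor) | O=P1(O)Oc2c(-c3c(C(C)C)cc(C(C)C)cc3C(C)C)cc3ccccc3c2-c2c(O1)c(-c1c(C(C)C)cc(C(C)C)cc1C(C)C)cc1ccccc21 | starting material
11 | (S)-7-methoxy-2-[8-methoxy-2,2-dimethyl-7-(3-methylbut-2-en-1-yl)-2H-chromen-6-yl]chromane | CC(C)=CCc1c([C@@H]2CCc3ccc(OC)cc3O2)cc2c(c1OC)OC(C)(C)C=C2 | intermediate
12 | (S)-Kazinol B | CC(C)=CCc1c([C@@H]2CCc3ccc(O)cc3O2)cc2c(c1O)OC(C)(C)C=C2 | target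

## Totals
Total steps: 6. Longest linear sequence: 5 (1 → 3 → 5 → 7 → 11 → 12, i.e. Steps 1, 2, 3, 5, 6).

## Three steps most likely to fail
1. **Step 5 (the proposed new oxa-[4+2])**: risks are o-QM dimerisation, low ee, Friedel–Crafts attack on the chromene arene, intramolecular cation–olefin cyclisation of the benzylic cation onto the ortho-prenyl alkene, and acid sensitivity of the chromene and prenyl groups.
   - Fallback using known chemistry: Claisen–Schmidt condensation of 5 with 2′-hydroxy-4′-methoxyacetophenone gives the chalcone.
   - Cinchona-thiourea or squaramide-catalysed intramolecular oxa-Michael addition gives the (S)-flavanone.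
   - NaBH4 reduction gives the flavan-4-ol, and Et3SiH/TFA (or B(C6F5)3) deoxygenation gives 11, followed by Step 6.
2. **Step 2 (ortho-lithiation/prenylation)**: risks are lithiation at C5 instead of C7, or SN2′ alkylation giving the reverse-prenyl product.
   - Fallback: build the 8-oxygenated chromene by a different route, starting from 3,4-dihydroxybenzaldehyde.
   - Selective 4-O-(1,1-dimethylpropargylation) and thermal cyclisation give the 8-hydroxychromene aldehyde.
   - O-Allylation at the 8-OH and aromatic Claisen rearrangement put the allyl group at C7.
   - Cross-metathesis with 2-methylbut-2-ene (Grubbs–Hoveyda II) gives the prenyl group, and MeI/K2CO3 gives 5.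
3. **Step 6 (double demethylation)**: risks are incomplete cleavage or decomposition at 130 °C.
   - Fallback: change the protecting-group strategy and remove silyl groups under mild, non-acidic conditions.
   - Take the 8-OH-free Claisen/metathesis intermediate from the Step 2 fallback and protect it as the TBS ether (TBSCl, imidazole) instead of methylating it.
   - Use 2-hydroxy-4-(TBSO)benzyl alcohol in Step 5.
   - Remove both TBS groups with TBAF in THF at 0 °C → rt.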